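**Plan**

1. Retrosynthetic cuts: first the C8–prenyl bond; then, in one operation, the three bonds around the side chain (benzylic C–propyl, benzylic C–CH2, and O5–C of the future carboxyl carbon, held as an acetal); then C6–CHO, O1–C8a and C4–C4a of the chromanone.
2. Enabling feature: C3 of the hexanoic acid chain is bonded to C6 of the chroman-4-one (ring atoms O1, C2, C3, C4, C4a, C5–C8, C8a), directly beside the C5 phenol oxygen. O5=C5–C6=CH(propyl) can therefore exist as an ortho-quinone methide, and the CH2–CO2H unit can arrive as a vinyl ether.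
3. Forward order: the pyranone ring is built first (aryllithium acylation for C4–C4a, fluoride displacement for O1–C8a) and C6 is formylated. The three-component step then joins propyl and the two-carbon unit while closing a temporary six-membered acetal ring on O5/C6. The prenyl group is coupled to C8, and the acetal ring is opened and oxidised to the acid.
4. Stereochemistry: C2 comes from ethyl (S)-3-hydroxybutanoate and C3 from its anti-selective Fráter–Seebach methylation, both carried with retention. The benzylic centre comes from the (1S,2R)-trans-2-phenylcyclohexyl vinyl ether in an endo [4+2] addition.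

Key step: step 10

Assumption: the ortho-quinone methide is taken to react as its (E) isomer through an endo transition state, and the (1S,2R) auxiliary is taken to deliver the R benzylic centre; if the sense were opposite, the mirror-image alcohol would be used in the same steps.

**Route**

Step 1
Reactants: 1 ethyl (S)-3-hydroxybutanoate
Product: 3 ethyl (2S,3S)-3-hydroxy-2-methylbutanoate, via dilithium ester dianion 2 (not isolated)
Conditions: LiN(i-Pr)2 (2.2 equiv), THF, −50 → −20 °C; MeI, DMPU, −78 → 0 °C; aq. NH4Cl
Reagents that add atoms: iodomethane, CI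
Why: Fráter–Seebach alkylation, in which the chelated alkoxide–enolate is methylated on the face away from the C3 methyl group, so the new C2 centre should be S (anti product).

Step 2
Reactants: 3 ethyl (2S,3S)-3-hydroxy-2-methylbutanoate
Product: 4 (2S,3S)-3-hydroxy-N-methoxy-N,2-dimethylbutanamide
Conditions: MeNH(OMe)·HCl, i-PrMgCl, THF, −20 → 0 °C
Reagents that add atoms: N,O-dimethylhydroxylamine hydrochloride, CNOC.Cl
Why: Weinreb aminolysis of the ester by the magnesium amide formed in the flask, a reaction that tolerates a free β-hydroxyl (as its alkoxide) and should not epimerise the α-centre.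

Step 3
Reactants: 5 1-fluoro-3,5-dimethoxybenzene
Product: 6 2-bromo-1-fluoro-3,5-dimethoxybenzene
Conditions: NBS, MeCN, 0 °C → rt
Reagents that add atoms: N-bromosuccinimide, O=C1CCC(=O)N1Br
Why: Electrophilic aromatic bromination should go to the carbon that is para to one methoxy group and ortho to the other (next to fluorine) rather than to the more crowded ortho/ortho site between the two methoxy groups, which fixes the position of the later carbon–lithium bond.

Step 4
Reactants: 6 2-bromo-1-fluoro-3,5-dimethoxybenzene; 4 (2S,3S)-3-hydroxy-N-methoxy-N,2-dimethylbutanamide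
Product: 9 (2S,3S)-1-(2-fluoro-4,6-dimethoxyphenyl)-3-hydroxy-2-methylbutan-1-one, via aryllithium 7 (not isolated), via dilithium tetrahedral adduct 8 (not isolated)
Conditions: 6 (2.3 equiv), n-BuLi (2.2 equiv), THF, −78 °C; then 4, −78 → −50 °C; aq. NH4Cl
Reagents that add atoms: none
Why: Bromine–lithium exchange gives the aryllithium regiospecifically below the temperature of LiF loss; one equivalent is consumed by the hydroxyl and the next acylates on the Weinreb amide, whose chelated adduct collapses only on quench, so over-addition and α-epimerisation are avoided.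

Step 5
Reactants: 9 (2S,3S)-1-(2-fluoro-4,6-dimethoxyphenyl)-3-hydroxy-2-methylbutan-1-one
Product: 10 (2S,3S)-5,7-dimethoxy-2,3-dimethylchroman-4-one
Conditions: NaH (1.0 equiv), THF, 0 °C → rt; AcOH quench
Reagents that add atoms: none
Why: Intramolecular SNAr in which the secondary alkoxide displaces the fluoride ortho to the ketone (both methoxy groups are meta to the C–F carbon and do not destabilise the anionic intermediate); O1–C8a forms without touching either stereocentre, so the anti aldol should become the trans chromanone.

Step 6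
Reactants: 10 (2S,3S)-5,7-dimethoxy-2,3-dimethylchroman-4-one
Product: 12 (2S,3S)-5-hydroxy-7-methoxy-2,3-dimethylchroman-4-one, via dichloroboron phenoxide 11 (not isolated)
Conditions: BCl3 (1.5 equiv), CH2Cl2, −78 → 0 °C; then H2O
Reagents that add atoms: none
Why: Chelation-directed Lewis acid demethylation, in which BCl3 bound to the C4 carbonyl cleaves only the peri 5-methoxy group and leaves the 7-methoxy group and the base-sensitive C2/C3 centres alone.

Step 7
Reactants: 12 (2S,3S)-5-hydroxy-7-methoxy-2,3-dimethylchroman-4-one
Product: 14 (2S,3S)-5-hydroxy-7-methoxy-2,3-dimethyl-4-oxochroman-6-carbaldehyde, via chloro methyl ether 13 (not isolated)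
Conditions: TiCl4 (3 equiv), Cl2CHOMe (1.2 equiv), CH2Cl2, −20 → 0 °C; then 1 M HCl
Reagents that add atoms: dichloromethyl methyl ether, COC(Cl)Cl; water, O
Why: Rieche formylation, in which the titanium phenoxide at O5 delivers the activated dichloromethyl ether to the adjacent C6 rather than to the remote C8, and aqueous acid hydrolyses the chloro ether to the aldehyde.

Step 8
Reactants: 14 (2S,3S)-5-hydroxy-7-methoxy-2,3-dimethyl-4-oxochroman-6-carbaldehyde
Product: 15 tert-butyl (2S,3S)-6-formyl-7-methoxy-2,3-dimethyl-4-oxochroman-5-yl carbonate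
Conditions: Boc2O, i-Pr2NEt, DMAP (cat.), CH2Cl2, 0 °C → rt
Reagents that add atoms: di-tert-butyl dicarbonate, CC(C)(C)OC(=O)OC(=O)OC(C)(C)C
Why: DMAP-catalysed O-acylation of the acidic, chelated phenol, the standard way to O-Boc salicylaldehydes.

Step 9
Reactants: 16 (1S,2R)-trans-2-phenylcyclohexanol
Product: 17 (1S,2R)-trans-2-phenylcyclohexyl vinyl ether
Conditions: Pd(OCOCF3)2 (cat.), 4,7-diphenyl-1,10-phenanthroline (cat.), Et3N (cat.), n-butyl vinyl ether (solvent), 75 °C
Reagents that add atoms: n-butyl vinyl ether, C=COCCCC
Why: Palladium-catalysed transfer vinylation driven by the excess of butyl vinyl ether; the carbinol C–O bond is not broken, so the auxiliary keeps its configuration.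

Step 10
Reactants: 15 tert-butyl (2S,3S)-6-formyl-7-methoxy-2,3-dimethyl-4-oxochroman-5-yl carbonate; 18 propylmagnesium bromide; 17 (1S,2R)-trans-2-phenylcyclohexyl vinyl ether
Product: 22 tricyclic acetal (acetal carbon R; benzylic carbon R; propyl and alkoxy cis), via magnesium alkoxide 19 (not isolated), via benzylic carbonate phenoxide 20 (not isolated), via ortho-quinone methide 21 (not isolated)
Conditions: 17 (3 equiv), n-PrMgBr (1.1 equiv), Et2O/toluene, −78 °C → rt; aq. NaHCO3
Reagents that add atoms: none
Why: At −78 °C the Grignard reagent adds to the aldehyde, which is far more electrophilic than the hindered, vinylogous-ester C4 ketone or the carbonate, giving alkoxide 19; the Boc group then migrates through a six-membered transition state (20), and on warming the magnesium phenoxide expels tert-butyl carbonate to unveil the ortho-quinone methide 21 (O5=C5–C6=CH–Pr), which the excess vinyl ether captures. The closest known reaction type is the Grignard-triggered generation of ortho-quinone methides from O-Boc salicylaldehydes with diastereoselective capture by chiral enol ethers. The one new ring, the six-membered acetal ring (O5, C5, C6, benzylic C, CH2, acetal C), closes by an inverse-electron-demand hetero-[4+2] cycloaddition that forms the benzylic C–CH2 and O5–acetal C bonds, the benzylic C–propyl bond having been made in the Grignard addition. The acetal carbon is set by the auxiliary, whose phenyl group shields one face of the vinyl ether, and the benzylic carbon follows from it because the alkoxy group approaches endo to the (E)-quinone methide, which places propyl and alkoxy cis (R at both new centres). The step needs aldehyde-selective addition, a single quinone methide geometry and cycloaddition faster than 1,5-hydrogen shift to the styrene; the low temperature, the magnesium-bridged carbonate on the O5 side (which turns the propyl group towards C7), the excess of electron-rich dienophile and the extra electrophilicity given by the C4 carbonyl conjugated with O5 should secure these.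

Step 11
Reactants: 22 tricyclic acetal
Product: 23 8-bromo tricyclic acetal
Conditions: NBS (1.05 equiv), MeCN, 0 °C
Reagents that add atoms: N-bromosuccinimide, O=C1CCC(=O)N1Br
Why: Electrophilic bromination at the only remaining C–H of the chromanone arene (C8, ortho to O1 and the methoxy group, para to O5); the acetal, the ketone and the unactivated phenyl ring of the auxiliary should not react.

Step 12
Reactants: 23 8-bromo tricyclic acetal; 24 tributyl(3-methylbut-2-en-1-yl)stannane
Product: 25 8-prenyl tricyclic acetal
Conditions: Pd2(dba)3 (cat.), P(t-Bu)3 (cat.), CsF, dioxane, 80 °C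
Reagents that add atoms: none
Why: Stille coupling in which the bulky, electron-rich phosphine allows oxidative addition of the hindered, electron-rich bromide, fluoride activates the stannane, and reductive elimination at the unsubstituted allyl terminus should give the linear prenyl group without any reagent that attacks the ketone.

Step 13
Reactants: 25 8-prenyl tricyclic acetal
Product: 26 (R)-3-[(2S,3S)-5-hydroxy-7-methoxy-2,3-dimethyl-8-(3-methylbut-2-en-1-yl)-4-oxochroman-6-yl]hexanal
Conditions: 1 M HCl, THF, rt
Reagents that add atoms: water, O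
Why: Acid-catalysed hydrolysis of the mixed aryl alkyl acetal through its oxocarbenium ion releases the auxiliary alcohol 16 for re-use and the aldehyde, whose freed 5-hydroxyl is held by the C4 carbonyl; the C8 prenyl group has no free ortho hydroxyl to cyclise onto and the benzylic centre is not involved.

Step 14
Reactants: 26 (R)-3-[(2S,3S)-5-hydroxy-7-methoxy-2,3-dimethyl-8-(3-methylbut-2-en-1-yl)-4-oxochroman-6-yl]hexanal
Product: 27 (R)-3-[(2S,3S)-5-hydroxy-7-methoxy-2,3-dimethyl-8-(3-methylbut-2-en-1-yl)-4-oxochroman-6-yl]hexanoic acid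
Conditions: NaClO2, NaH2PO4, 2-methyl-2-butene (large excess), t-BuOH/H2O, 0 °C → rt
Reagents that add atoms: sodium chlorite, [Na+].[O-]Cl=O
Why: Pinnick oxidation of the aldehyde to the acid under buffered conditions; the excess alkene scavenger protects the prenyl group, the arene is fully substituted, and no stereocentre is enolisable under these conditions.

**Compound list**

1 | ethyl (S)-3-hydroxybutanoate | CCOC(=O)C[C@H](C)O | starting material
2 | dilithium alkoxide–enolate (dianion) of 1 | CCOC(O[Li])=C[C@H](C)O[Li] | intermediate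
3 | ethyl (2S,3S)-3-hydroxy-2-methylbutanoate | CCOC(=O)[C@@H](C)[C@H](C)O | intermediate
4 | (2S,3S)-3-hydroxy-N-methoxy-N,2-dimethylbutanamide | CON(C)C(=O)[C@@H](C)[C@H](C)O | intermediate
5 | 1-fluoro-3,5-dimethoxybenzene | COc1cc(F)cc(OC)c1 | starting material
6 | 2-bromo-1-fluoro-3,5-dimethoxybenzene | COc1cc(F)c(Br)c(OC)c1 | intermediate
7 | (2-fluoro-4,6-dimethoxyphenyl)lithium | COc1cc(F)c([Li])c(OC)c1 | intermediate
8 | dilithium tetrahedral adduct of 7 and 4 (O-lithio hemiaminal and β-lithium alkoxide; hemiaminal carbon undefined) | COc1cc(F)c(c(OC)c1)C(O[Li])(N(C)OC)[C@@H](C)[C@H](C)O[Li] | intermediate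
9 | (2S,3S)-1-(2-fluoro-4,6-dimethoxyphenyl)-3-hydroxy-2-methylbutan-1-one | COc1cc(F)c(c(OC)c1)C(=O)[C@@H](C)[C@H](C)O | intermediate
10 | (2S,3S)-5,7-dimethoxy-2,3-dimethylchroman-4-one (trans) | COc1cc(OC)c2c(c1)O[C@@H](C)[C@H](C)C2=O | intermediate
11 | dichloroboron 5-phenoxide of 12 (boron chelated by the C4 carbonyl) | COc1cc(OB(Cl)Cl)c2c(c1)O[C@@H](C)[C@H](C)C2=O | intermediate
12 | (2S,3S)-5-hydroxy-7-methoxy-2,3-dimethylchroman-4-one | COc1cc(O)c2c(c1)O[C@@H](C)[C@H](C)C2=O | intermediate
13 | (2S,3S)-6-[chloro(methoxy)methyl]-5-hydroxy-7-methoxy-2,3-dimethylchroman-4-one (titanium-bound in the flask) | COC(Cl)c1c(O)c2c(cc1OC)O[C@@H](C)[C@H](C)C2=O | intermediate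
14 | (2S,3S)-5-hydroxy-7-methoxy-2,3-dimethyl-4-oxochroman-6-carbaldehyde | O=Cc1c(O)c2c(cc1OC)O[C@@H](C)[C@H](C)C2=O | intermediate
15 | tert-butyl (2S,3S)-6-formyl-7-methoxy-2,3-dimethyl-4-oxochroman-5-yl carbonate | O=Cc1c(OC(=O)OC(C)(C)C)c2c(cc1OC)O[C@@H](C)[C@H](C)C2=O | intermediate
16 | (1S,2R)-trans-2-phenylcyclohexanol | O[C@H]1CCCC[C@@H]1c1ccccc1 | starting material
17 | (1S,2R)-trans-2-phenylcyclohexyl vinyl ether | C=CO[C@H]1CCCC[C@@H]1c1ccccc1 | intermediate
18 | propylmagnesium bromide | CCC[Mg]Br | starting material
19 | bromomagnesium alkoxide from addition of 18 to the aldehyde of 15 (carbinol carbon as both epimers) | CCCC(O[Mg]Br)c1c(OC(=O)OC(C)(C)C)c2c(cc1OC)O[C@@H](C)[C@H](C)C2=O | intermediate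
20 | bromomagnesium 5-phenoxide carrying the benzylic tert-butyl carbonate (after Boc migration) | CCCC(OC(=O)OC(C)(C)C)c1c(O[Mg]Br)c2c(cc1OC)O[C@@H](C)[C@H](C)C2=O | intermediate
21 | (E)-ortho-quinone methide: (2S,3S)-6-butylidene-7-methoxy-2,3-dimethyl-2,3-dihydrochromene-4,5-dione, propyl on the C7 side | CCC/C=C1\C(OC)=CC2=C(C1=O)C(=O)[C@@H](C)[C@H](C)O2 | intermediate
22 | tricyclic acetal: (2S,3S)-7-methoxy-2,3-dimethylchroman-4-one with O5 and C6 bridged by –CH(OR*)–CH2–CH(n-Pr)–, R* = (1S,2R)-2-phenylcyclohexyl; acetal carbon R, benzylic carbon R, OR* and propyl cis | CCC[C@H](C[C@H](O[C@H]4CCCC[C@@H]4c5ccccc5)O2)c1c2c3c(cc1OC)O[C@@H](C)[C@H](C)C3=O | intermediate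
23 | 8-bromo derivative of 22 | CCC[C@H](C[C@H](O[C@H]4CCCC[C@@H]4c5ccccc5)O2)c1c2c3c(c(Br)c1OC)O[C@@H](C)[C@H](C)C3=O | intermediate
24 | tributyl(3-methylbut-2-en-1-yl)stannane | CCCC[Sn](CCCC)(CCCC)CC=C(C)C | starting material
25 | 8-(3-methylbut-2-en-1-yl) derivative of 22 | CCC[C@H](C[C@H](O[C@H]4CCCC[C@@H]4c5ccccc5)O2)c1c2c3c(c(CC=C(C)C)c1OC)O[C@@H](C)[C@H](C)C3=O | intermediate
26 | (R)-3-[(2S,3S)-5-hydroxy-7-methoxy-2,3-dimethyl-8-(3-methylbut-2-en-1-yl)-4-oxochroman-6-yl]hexanal (drawn as the open hydroxy aldehyde; ring–chain tautomerism with its cyclic hemiacetal does not matter for step 14) | CCC[C@H](CC=O)c1c(O)c2c(c(CC=C(C)C)c1OC)O[C@@H](C)[C@H](C)C2=O | intermediate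
27 | (R)-3-[(2S,3S)-5-hydroxy-7-methoxy-2,3-dimethyl-8-(3-methylbut-2-en-1-yl)-4-oxochroman-6-yl]hexanoic acid | CCC[C@H](CC(=O)O)c1c(O)c2c(c(CC=C(C)C)c1OC)O[C@@H](C)[C@H](C)C2=O | target

**Step count and risks**

Total: 14 steps. Longest linear sequence: 12 steps (1 → 3 → 4 → 9 → 10 → 12 → 14 → 15 → 22 → 23 → 25 → 26 → 27; steps 3 and 9 are one-step side branches).

Most likely to fail:

1. Step 10. The ortho-quinone methide may tautomerise by 1,5-hydrogen shift before it is captured. It may also form in both alkene geometries or be approached exo, which would erode the benzylic selectivity. The Grignard reagent may attack the carbonate or the C4 ketone. Fallback, setting out from 14 (step 8 omitted): Wittig olefination with Ph3P=CHCO2Et in N,N-diethylaniline at reflux would give the cinnamate ester F1, which lactonises in the same pot to the pyranone-fused chromanone (coumarin) F2. Copper-catalysed asymmetric conjugate addition of propylmagnesium bromide (CuBr·SMe2, the enantiomer of a Josiphos-type ferrocenyl diphosphine that gives the R centre, CH2Cl2, −75 °C) would set the benzylic centre in the 4-propyl dihydrocoumarin F3. Bromination at C8 (NBS, MeCN) would give the bromo lactone F4, Stille coupling with 24 under the conditions of step 12 the prenyl lactone F5, and saponification (LiOH, THF/H2O, careful acidification) would return to the route at 27.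

2. Step 7. Formylation may occur at C8 (para to O5) in competition with C6, or twice. Fallback, setting out from 12: O-allylation (allyl bromide, K2CO3, DMF) would give the 5-allyl ether F6. Aromatic Claisen rearrangement (N,N-diethylaniline, 190 °C) can deliver the allyl group only to C6, because the other ortho position is the ring fusion C4a, and would give the 6-allyl phenol F7. Alkene isomerisation with PdCl2(MeCN)2 would give the 6-(E)-propenyl phenol F8, and Lemieux–Johnson cleavage (OsO4 cat., NaIO4, 2,6-lutidine, dioxane/H2O) would return to the route at 14.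

3. Step 5. Retro-aldol cleavage or dehydration of the aldolate may outrun fluoride displacement, with loss of both stereocentres, and the product may ring-open under base. Fallback, setting out from 3 (steps 2 to 5 omitted): palladium-catalysed C–O coupling of the secondary alcohol with 1-bromo-3,5-dimethoxybenzene (Pd2(dba)3, RockPhos, Cs2CO3, toluene, 90 °C), which leaves the carbinol C–O bond intact and involves no ketone, would give the aryl ether ester F9. Saponification (LiOH, THF/H2O) would give the acid F10, and intramolecular Friedel–Crafts acylation (trifluoroacetic anhydride, CH2Cl2, 0 °C) onto the symmetrical dimethoxyphenyl ring would close C4–C4a and return to the route at 10.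

**Further compounds**

F1 | step 10 | ethyl 3-[(2S,3S)-5-hydroxy-7-methoxy-2,3-dimethyl-4-oxochroman-6-yl]prop-2-enoate (E/Z, not isolated) | CCOC(=O)C=Cc1c(O)c2c(cc1OC)O[C@@H](C)[C@H](C)C2=O
F2 | step 10 | coumarin: (2S,3S)-7-methoxy-2,3-dimethylchroman-4-one with O5 and C6 bridged by –C(=O)–CH=CH– | COc1cc2c(c3c1C=CC(=O)O3)C(=O)[C@@H](C)[C@H](C)O2
F3 | step 10 | dihydrocoumarin: O5 and C6 bridged by –C(=O)–CH2–CH(n-Pr)–, benzylic carbon R | CCC[C@H](CC(=O)O3)c1c3c2c(cc1OC)O[C@@H](C)[C@H](C)C2=O
F4 | step 10 | 8-bromo derivative of F3 | CCC[C@H](CC(=O)O3)c1c3c2c(c(Br)c1OC)O[C@@H](C)[C@H](C)C2=O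
F5 | step 10 | 8-(3-methylbut-2-en-1-yl) derivative of F3 | CCC[C@H](CC(=O)O3)c1c3c2c(c(CC=C(C)C)c1OC)O[C@@H](C)[C@H](C)C2=O
F6 | step 7 | (2S,3S)-5-(allyloxy)-7-methoxy-2,3-dimethylchroman-4-one | COc1cc(OCC=C)c2c(c1)O[C@@H](C)[C@H](C)C2=O
F7 | step 7 | (2S,3S)-6-allyl-5-hydroxy-7-methoxy-2,3-dimethylchroman-4-one | C=CCc1c(O)c2c(cc1OC)O[C@@H](C)[C@H](C)C2=O
F8 | step 7 | (2S,3S)-5-hydroxy-7-methoxy-2,3-dimethyl-6-[(E)-prop-1-enyl]chroman-4-one | C/C=C/c1c(O)c2c(cc1OC)O[C@@H](C)[C@H](C)C2=O
F9 | step 5 | ethyl (2S,3S)-3-(3,5-dimethoxyphenoxy)-2-methylbutanoate | CCOC(=O)[C@@H](C)[C@H](C)Oc1cc(OC)cc(OC)c1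
F10 | step 5 | (2S,3S)-3-(3,5-dimethoxyphenoxy)-2-methylbutanoic acid | OC(=O)[C@@H](C)[C@H](C)Oc1cc(OC)cc(OC)c1
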